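**Retrosynthetic overview**
1. Target ⇒ its 3'-O-benzyl ether, opened by hydrogenolysis in the last step.
2. Ring C ⇒ aryl 1-arylvinyl ether + CO. A new carbonylative double C–H annulation makes C3–C4 and C4–C4a in one step.
3. Vinyl ether ⇒ aryl benzoate. Ester methylenation brings in C3, and the ester O–C(acyl) bond becomes O1–C2. The benzoate comes from 2,3-dimethoxyphenol (ring A) and O-benzylated 3-hydroxy-4,5-dimethoxybenzoic acid (ring B).
4. Ring order: rings A and B are bought as intact arenes. Ring C is the only ring formed, in the step before the last.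

Assumption: the target has no stereocentre and is achiral, so the "single enantiomer" is the compound itself and no step needs stereocontrol.

**Route**

Step 1
Reactants: 1 methyl 3-hydroxy-4,5-dimethoxybenzoate
Product: 2 methyl 3-(benzyloxy)-4,5-dimethoxybenzoate
Conditions: BnBr (1.2 equiv), K2CO3 (2 equiv), DMF, 60 °C, 4 h
Reagents that add atoms: benzyl bromide, BrCc1ccccc1
Why: Williamson ether synthesis, in which the phenoxide formed by K2CO3 displaces bromide from benzyl bromide (SN2) while the methyl ester stays inert.

Step 2
Reactants: 2 methyl 3-(benzyloxy)-4,5-dimethoxybenzoate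
Product: 4 3-(benzyloxy)-4,5-dimethoxybenzoic acid, via lithium carboxylate 3 (not isolated)
Conditions: LiOH·H2O (3 equiv), THF/MeOH/H2O (3:1:1), 50 °C; then 1 M HCl to pH 2
Reagents that add atoms: lithium hydroxide, [Li+].[OH-]
Why: Ester saponification (addition–elimination at the acyl carbon) followed by acidification, and benzyl and methyl aryl ethers are stable to aqueous base and dilute acid.

Step 3
Reactants: 4 3-(benzyloxy)-4,5-dimethoxybenzoic acid; 5 2,3-dimethoxyphenol
Product: 6 2,3-dimethoxyphenyl 3-(benzyloxy)-4,5-dimethoxybenzoate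
Conditions: DCC (1.1 equiv), DMAP (10 mol %), CH2Cl2, 0 °C to rt, 12 h
Reagents that add atoms: none
Why: Steglich esterification, in which DCC activates the acid and DMAP passes the acyl group to the moderately hindered phenol under neutral conditions that touch no ether.

Step 4
Reactants: 6 2,3-dimethoxyphenyl 3-(benzyloxy)-4,5-dimethoxybenzoate
Product: 7 1-(benzyloxy)-5-[1-(2,3-dimethoxyphenoxy)ethenyl]-2,3-dimethoxybenzene
Conditions: Cp2TiMe2 (2.5 equiv), toluene, 75 °C, dark, 16 h; filtration through basic alumina (1% Et3N in eluent)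
Reagents that add atoms: dimethyltitanocene Cp2TiMe2, C[Ti+2]C.c1cc[cH-]c1.c1cc[cH-]c1
Why: Petasis methylenation, in which thermolysis of Cp2TiMe2 gives the titanium methylidene that olefinates the ester C=O (aryl benzoates are standard substrates for titanium-carbene methylenation), driven by the strong Ti=O bond under non-basic, non-acidic conditions.

Step 5
Reactants: 7 1-(benzyloxy)-5-[1-(2,3-dimethoxyphenoxy)ethenyl]-2,3-dimethoxybenzene
Product: 10 3'-(benzyloxy)-4',5',7,8-tetramethoxyflavone, via oxapalladacycle 8 (not isolated), via acylpalladacycle 9 (not isolated)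
Conditions: Pd(OAc)2 (10 mol %), N-acetylglycine (20 mol %), 2,6-dimethyl-1,4-benzoquinone (1.5 equiv), CO (1 atm), 4 Å MS, 1,4-dioxane, 90 °C, 18 h
Reagents that add atoms: carbon monoxide, [C-]#[O+]
Why: Proposed new method: oxidative carbonylative double C–H annulation of an aryl 1-arylvinyl ether, in which Pd(OAc)2 (divalent palladium) palladates the nucleophilic CH2 terminus of the enol ether, N-acetylglycine-assisted concerted metalation–deprotonation then takes the only free ortho C–H of ring A (para to a methoxy group and carrying one ortho neighbour only, hence favoured over the doubly flanked C–H bonds of ring B) to give the six-membered oxapalladacycle 8, CO inserts to give 9 faster than 8 can collapse to a 2-arylbenzofuran, C–C reductive elimination closes ring C as the 4-pyranone and releases zerovalent palladium, and the quinone re-oxidises it while using up the two equivalents of AcOH so that the dry medium stays near neutral and the enol ether is not hydrolysed; the closest known reaction types are the palladium-catalysed double C–H carbonylation of diaryl ethers to xanthones, the oxidative C–H/C–H cyclisation of 3-aryloxyacrylates to benzofurans and the oxidative cyclocarbonylation of 2-vinylphenols to coumarins, none of which joins an alkenyl C–H, an aryl C–H and CO across an ether oxygen to build a flavone.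

Step 6
Reactants: 10 3'-(benzyloxy)-4',5',7,8-tetramethoxyflavone
Product: 11 3'-hydroxy-4',5',7,8-tetramethoxyflavone
Conditions: H2 (1 atm), 10% Pd/C (10 wt %), EtOAc/MeOH (1:1), rt, 2–3 h, stopped at one equivalent of H2
Reagents that add atoms: none
Why: Catalytic hydrogenolysis of the benzylic C–O bond, which at 1 atm and room temperature is much faster than reduction of the vinylogous-ester C2=C3 bond of a flavone and leaves the four methyl ethers untouched.

**Compound list**
1 | methyl 3-hydroxy-4,5-dimethoxybenzoate | COC(=O)c1cc(O)c(OC)c(OC)c1 | starting material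
2 | methyl 3-(benzyloxy)-4,5-dimethoxybenzoate | COC(=O)c1cc(OCc2ccccc2)c(OC)c(OC)c1 | intermediate
3 | lithium 3-(benzyloxy)-4,5-dimethoxybenzoate | [Li+].[O-]C(=O)c1cc(OCc2ccccc2)c(OC)c(OC)c1 | intermediate
4 | 3-(benzyloxy)-4,5-dimethoxybenzoic acid | OC(=O)c1cc(OCc2ccccc2)c(OC)c(OC)c1 | intermediate
5 | 2,3-dimethoxyphenol | COc1cccc(O)c1OC | starting material
6 | 2,3-dimethoxyphenyl 3-(benzyloxy)-4,5-dimethoxybenzoate | COc1cccc(OC(=O)c2cc(OCc3ccccc3)c(OC)c(OC)c2)c1OC | intermediate
7 | 1-(benzyloxy)-5-[1-(2,3-dimethoxyphenoxy)ethenyl]-2,3-dimethoxybenzene | C=C(Oc1cccc(OC)c1OC)c1cc(OCc2ccccc2)c(OC)c(OC)c1 | intermediate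
8 | six-membered oxapalladacycle, divalent palladium bound to the vinyl CH and to C6 of ring A (ancillary ligands omitted) | COc1ccc2[Pd]C=C(Oc2c1OC)c1cc(OCc2ccccc2)c(OC)c(OC)c1 | intermediate
9 | seven-membered acylpalladacycle formed by CO insertion into the Pd–vinyl bond of 8 (ancillary ligands omitted) | COc1ccc2[Pd]C(=O)C=C(Oc2c1OC)c1cc(OCc2ccccc2)c(OC)c(OC)c1 | intermediate
10 | 3'-(benzyloxy)-4',5',7,8-tetramethoxyflavone | COc1cc(-c2cc(=O)c3ccc(OC)c(OC)c3o2)cc(OCc2ccccc2)c1OC | intermediate
11 | 3'-hydroxy-4',5',7,8-tetramethoxyflavone | COc1cc(-c2cc(=O)c3ccc(OC)c(OC)c3o2)cc(O)c1OC | target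

**Total step count:** 6.

**Longest linear sequence:** 6 steps (1 → 2 → 4 → 6 → 7 → 10 → 11). Phenol 5 enters at step 3.

**The three steps most likely to fail**

**Step 5, the proposed new step.**
- Oxapalladacycle 8 may collapse directly to the 2-arylbenzofuran.
- The vinylpalladium species may instead activate ring B and give a 3-aryloxyindenone.
- Traces of water may hydrolyse 7.
- CO may reduce the catalyst to palladium black.

The fallback is the Baker–Venkataraman route, which is known chemistry. It sets out from acid 4 and comes back to the route at 10. Acid 4 is esterified (DCC, DMAP, CH2Cl2) with purchased 2'-hydroxy-3',4'-dimethoxyacetophenone F1 to give 6-acetyl-2,3-dimethoxyphenyl 3-(benzyloxy)-4,5-dimethoxybenzoate F2. KOtBu in THF at room temperature moves the aroyl group from oxygen to the ketone enolate carbon and gives 1-[3-(benzyloxy)-4,5-dimethoxyphenyl]-3-(2-hydroxy-3,4-dimethoxyphenyl)propane-1,3-dione F3. Catalytic p-TsOH in refluxing toluene then closes ring C by cyclodehydration to 10.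

**Step 4.**
- Methylenation of the electron-rich, ortho-substituted aryl benzoate may stall.
- The acid-labile enol ether 7 may be lost on isolation.

The fallback builds the vinyl–O bond by cross-coupling instead of by carbonyl olefination. It sets out from acid 4 and comes back at 7. Acid 4 is treated with MeLi (2.2 equiv, THF, 0 °C) to give 1-[3-(benzyloxy)-4,5-dimethoxyphenyl]ethanone F4. KHMDS and PhNTf2 (THF, −78 °C) convert this into 1-[3-(benzyloxy)-4,5-dimethoxyphenyl]ethenyl trifluoromethanesulfonate F5. Palladium-catalysed C–O coupling of F5 with phenol 5 gives 7 (Pd2(dba)3, 2-(di-tert-butylphosphino)biphenyl, NaOtBu, toluene, 100 °C).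

**Step 6.**
- Over-reduction of C2=C3 to the flavanone may compete with debenzylation.

The fallback replaces the reductive cleavage by a Lewis-acid cleavage with cation capture. It sets out from 10 and comes back at 11. BCl3 (2 equiv) and pentamethylbenzene (3 equiv) in CH2Cl2 at −78 °C remove the benzyl group. At that temperature the aryl methyl ethers and the enone are not touched. New compounds on this way: none F0.

**Further compounds**
F1 | step 5 | 2'-hydroxy-3',4'-dimethoxyacetophenone | CC(=O)c1ccc(OC)c(OC)c1O
F2 | step 5 | 6-acetyl-2,3-dimethoxyphenyl 3-(benzyloxy)-4,5-dimethoxybenzoate | CC(=O)c1ccc(OC)c(OC)c1OC(=O)c1cc(OCc2ccccc2)c(OC)c(OC)c1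
F3 | step 5 | 1-[3-(benzyloxy)-4,5-dimethoxyphenyl]-3-(2-hydroxy-3,4-dimethoxyphenyl)propane-1,3-dione | O=C(CC(=O)c1ccc(OC)c(OC)c1O)c1cc(OCc2ccccc2)c(OC)c(OC)c1
F4 | step 4 | 1-[3-(benzyloxy)-4,5-dimethoxyphenyl]ethanone | CC(=O)c1cc(OCc2ccccc2)c(OC)c(OC)c1
F5 | step 4 | 1-[3-(benzyloxy)-4,5-dimethoxyphenyl]ethenyl trifluoromethanesulfonate | C=C(OS(=O)(=O)C(F)(F)F)c1cc(OCc2ccccc2)c(OC)c(OC)c1
F0 | step 6 | none | none
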